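Counting is the easy step. I take one partner per target, so the partner charged sets a ceiling of 70.0 % target.

common to all: starting material 0.20 M; initiator 1 mol%; radical scavenger 0.022 mol%
- beta: partner 0.70 equiv; temperature 100 °C; the very flask that is asked about, followed so far
- eta: partner 0.70 equiv; temperature 106 °C; run made earlier
- flask: partner 0.700 equiv; temperature 100 °C; time 8.0 d

| run | time / h | target / % |
|---|---|---|
| beta | 12.0 | 16.0 |
| beta | 30.0 | 41.7 |
| beta | 72.0 | 60.4 |
| beta | 144 | 61.4 |
| eta | 12.0 | 28.9 |
| eta | 30.0 | 53.1 |
| eta | 72.0 | 62.4 |
| eta | 144 | 59.5 |

(readings scatter by 0.5 percentage points)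

- violet: change nothing and wait 4.0 d more
- ochre: at 8.0 d take out 90 % of the target then present, then wait 4.0 d
- red: at 8.0 d add partner, 50.0 % of the amount charged, then wait 4.0 d
- blue: at 8.0 d raise the temperature by 20 K, then wait 4.0 d

- what is taken out of target is counted as made
- what was read earlier has a scatter of 0.5 percentage points, one standard deviation
- additions bring no volume worth counting

* target, in percent of the starting material first charged, at 8.0 d
* what to do for the largest gain in target; "none" if nothing gains more than 2 percentage points (violet / ochre / red / blue / none)
* target present, with what was taken out counted in, in percent of the starting material first charged, after ochre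
* target present, with what was taken out counted in, in percent of the starting material first charged, after blue

The last beta reading stands at 61.4 %, below that ceiling. The hotter eta flask falls from 62.4 % to 59.5 % between 72.0 h and 144 h. So target is being lost in the eta flask, and I carry that slope, read at the higher temperature, over to the beta flask as a rough figure:

now ≈ 61.4 % − slope × (8.0 d − 144 h) = 59.5 %

My guess, which these readings cannot test, is that each lost target takes one starting material with it. Then:

free = 1 − 2 × 0.700 + target = 19.5 %

This free share is the charge, less what the partner turned over if it has reacted to the end, less what lost target took.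

Now the settings, by hand.

Violet: the same slope costs 3.9 percentage points.

Ochre: 10.0 % of the target stays exposed, so I expect 59.1 %, no gain.

Red: the dose allows 35.0 %, more than the free share, so starting material becomes the limiting reagent, and I expect a gain near 20 points.

Blue: the last eta reading lies below the one before it, while the last beta reading lies above its own, so I put blue below violet's 55.6 %.

The forecast gives 59.5 % at the time of looking, chooses red, and puts ochre at 59.4 % and blue at 45 %. It holds “about 0.31 starting material remains”, and there we part, since I reckon 19.5 %.

The flask gives 60.1 % and chooses red. Violet changes the target by −3.2 points, ochre by −0.28 points, red by 19 points and blue by −8.7 points, with 59.8 % after ochre and 51.4 % after blue.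

    first chain carrier → ended carrier (k = 3.50 min⁻¹, Ea = 107 kJ mol⁻¹)
    2 first chain carrier → ended chains A (k = 1.00 × 10⁸ L mol⁻¹ s⁻¹, Ea = 14.0 kJ mol⁻¹)
    starting material + second chain carrier → released group + first chain carrier (k = 28000 L mol⁻¹ s⁻¹, Ea = 8.00 kJ mol⁻¹)
    first chain carrier + radical scavenger → ended chains C (k = 6.50 × 10⁶ L mol⁻¹ s⁻¹, Ea = 19.0 kJ mol⁻¹)
    2 second chain carrier → ended chains B (k = 1.20 × 10⁷ L mol⁻¹ s⁻¹, Ea = 19.0 kJ mol⁻¹)
    partner + first chain carrier → target + second chain carrier (k = 2.10 × 10⁵ L mol⁻¹ min⁻¹, Ea = 22.0 kJ mol⁻¹)
    starting material + target → side product (k = 2.70 × 10⁻⁴ L mol⁻¹ min⁻¹, Ea = 79.0 kJ mol⁻¹)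
    initiator → 2 initiating radical (k = 3.40 × 10⁻⁵ min⁻¹, Ea = 125 kJ mol⁻¹)
    starting material + initiating radical → capped initiator + first chain carrier (k = 2.10 × 10⁵ L mol⁻¹ s⁻¹, Ea = 40.0 kJ mol⁻¹)
    (constants at 100 °C)

With the computed target, and partner down to 0.11 % of its charge, the count gives 20.1 % free, and the flask holds 20 % of its starting material. The flask is not at rest. Left until 1920 h, its target sinks to 43.1 %, its side product climbs from 19.7 % to 53.8 %, and its starting material falls to 1.12 %.

In the neighbour flask with 0.420 equiv of partner and 31.5 % target, the count gives 47.5 % free. The simulation of that flask holds 46.9 % of starting material.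

The runs are simulated with made-up constants; the scatter is artificial.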